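## Assumptions
- Rohitukine is a plant isolate, so it is not treated as a starting material. The route builds it and then acylates it.
- Reagents that lose all their atoms (acids, bases, catalysts, solvents, activators) are named in the conditions but not numbered.
- Ring closure of the diketone (Step 7) is assumed to give the 8-piperidinyl chromone under thermodynamic control.
- Which enantiomer of the Ru catalyst gives (3S,4R) is assumed to be (R,R), to be confirmed by screening both.

## Retrosynthesis
1. Cleave the 3-O-veratroyl ester to give (3S,4R)-rohitukine (12). It is installed last because BBr3- or HCl-type demethylation would also strip the ester's own OMe groups.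
2. The 2-methylchromone (pyranone) ring is the last ring formed. It comes from an aryl methyl ketone by Claisen condensation with EtOAc, then demethylative cyclodehydration of the 2,4,6-trimethoxyaryl 1,3-diketone.
3. The aryl ketone comes from Friedel–Crafts acetylation of the symmetric trimethoxyarene on cis-(3S,4R)-3-hydroxy-4-arylpiperidine (7).
4. Alcohol 7 comes from dynamic kinetic resolution by asymmetric transfer hydrogenation (DKR-ATH) of racemic 4-aryl-3-piperidone (6). Ketone 6 is made by oxidising the hydroboration product (5) of the tetrahydropyridine (3), which comes from 1-methyl-4-piperidone and 1,3,5-trimethoxybenzene.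
5. The piperidine ring is pre-formed (it comes from the piperidone). The order of ring formation is piperidine, then arene acylation, then pyranone.

## Route

**Step 1**
Reactants: 1 (1,3,5-trimethoxybenzene), 2 (1-methyl-4-piperidone)
Product: 3, 1-methyl-4-(2,4,6-trimethoxyphenyl)-1,2,3,6-tetrahydropyridine
Conditions: AcOH, conc. HCl, 90 °C; then NaOH work-up
Reagents that add atoms: none (net loss of H2O)
Why: Acid-mediated Friedel–Crafts addition of the electron-rich arene to the protonated ketone gives a tertiary benzylic cation or carbinol. This dehydrates to the conjugated trisubstituted alkene. No stereocenter forms.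

**Step 2**
Reactants: 3, 4 (hydrogen peroxide)
Product: 5, (±)-trans-1-methyl-4-(2,4,6-trimethoxyphenyl)piperidin-3-ol
Conditions: NaBH4, BF3·OEt2, diglyme, 25 °C; then 3 M NaOH, 30% H2O2, 50 °C
Reagents that add atoms: hydrogen peroxide, OO (supplies the OH oxygen); NaBH4 adds only H
Why: In situ diborane adds to the alkene (hydroboration–oxidation) with boron at the less hindered C3. Syn addition of H and B, followed by oxidation with retention, puts OH trans to the aryl group. The product is racemic. Both centres are erased in the next step, so this is harmless.

**Step 3**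
Reactants: 5
Product: 6, (±)-1-methyl-4-(2,4,6-trimethoxyphenyl)piperidin-3-one
Conditions: (COCl)2, DMSO, CH2Cl2, −78 °C; then Et3N, −78 °C → 0 °C; crude ketone used directly
Reagents that add atoms: none
Why: Swern oxidation converts the secondary alcohol to the ketone and does not oxidise the tertiary amine. C4 becomes an epimerisable α-aryl stereocenter, which is needed for the dynamic kinetic resolution.

**Step 4**
Reactants: 6
Product: 7, (3S,4R)-1-methyl-4-(2,4,6-trimethoxyphenyl)piperidin-3-ol (cis)
Conditions: RuCl[(R,R)-TsDPEN](p-cymene) (2 mol%), HCO2H–Et3N (5:2), CH2Cl2, 30 °C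
Reagents that add atoms: none (formate supplies only hydrogen)
Why: Noyori–Ikariya asymmetric transfer hydrogenation with dynamic kinetic resolution. Et3N/formate epimerises C4 faster than reduction, and the chiral Ru–H reduces one enantioface of one ketone epimer. This sets C3 and C4 together, as the cis (3S,4R) pair.

**Step 5**
Reactants: 7, 8 (acetic anhydride)
Product: 9, (3S,4R)-4-(3-acetyl-2,4,6-trimethoxyphenyl)-1-methylpiperidin-3-yl acetate
Conditions: Ac2O, BF3·OEt2, 50 °C
Reagents that add atoms: acetic anhydride, CC(=O)OC(C)=O
Why: BF3-promoted Friedel–Crafts acetylation goes at the only free arene positions, which are equivalent by symmetry, so there is no regiochemical problem. The 3-OH is acetylated at the same time and so is protected. Both stereocenters are untouched.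

**Step 6**
Reactants: 9, 10 (ethyl acetate)
Product: 11, 1-{2,4,6-trimethoxy-3-[(3S,4R)-3-hydroxy-1-methylpiperidin-4-yl]phenyl}butane-1,3-dione
Conditions: NaH, EtOAc, reflux; then K2CO3, MeOH, 25 °C
Reagents that add atoms: ethyl acetate, CCOC(C)=O (supplies the CH3C=O unit)
Why: Claisen condensation of the methyl-ketone enolate with EtOAc gives the 1,3-diketone. Methanolysis then removes the secondary acetate while the ketone oxygens and stereocenters are untouched.

**Step 7**
Reactants: 11
Product: 12, rohitukine, 5,7-dihydroxy-8-[(3S,4R)-3-hydroxy-1-methylpiperidin-4-yl]-2-methylchromone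
Conditions: pyridine·HCl, 180 °C, 30–60 min; then basify to pH 9
Reagents that add atoms: none
Why: Pyridinium chloride cleaves all three aryl methyl ethers. The freed ortho-phenol then attacks the distal ketone and dehydrates to the 2-methylchromone (cyclodehydration). The C3 and C4 stereocenters are not involved.

**Step 8**
Reactants: 12, 13 (3,4-dimethoxybenzoyl chloride)
Product: 14, chrotacumine D
Conditions: 3,4-(MeO)2C6H3COCl (1.3 equiv), CF3CO2H, 0 °C → 25 °C; then aqueous NaHCO3
Reagents that add atoms: 3,4-dimethoxybenzoyl chloride, COc1ccc(C(=O)Cl)cc1OC
Why: Under acidic, base-free conditions the amine is protonated and the phenols are non-nucleophilic (5-OH chelated, 7-OH neutral). The aliphatic 3-OH is therefore acylated chemoselectively. This is O-acylation with retention, so the stereocenters are unchanged.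

## Compound list
1 | 1,3,5-trimethoxybenzene | COc1cc(OC)cc(OC)c1 | starting material
2 | 1-methyl-4-piperidone | CN1CCC(=O)CC1 | starting material
3 | 1-methyl-4-(2,4,6-trimethoxyphenyl)-1,2,3,6-tetrahydropyridine | CN1CCC(=CC1)c1c(OC)cc(OC)cc1OC | intermediate
4 | hydrogen peroxide | OO | reagent (starting material)
5 | (±)-trans-1-methyl-4-(2,4,6-trimethoxyphenyl)piperidin-3-ol (racemic; one enantiomer drawn) | O[C@@H]2CN(C)CC[C@H]2c2c(OC)cc(OC)cc2OC | intermediate
6 | (±)-1-methyl-4-(2,4,6-trimethoxyphenyl)piperidin-3-one | CN1CCC(C(=O)C1)c1c(OC)cc(OC)cc1OC | intermediate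
7 | (3S,4R)-1-methyl-4-(2,4,6-trimethoxyphenyl)piperidin-3-ol | O[C@@H]2CN(C)CC[C@@H]2c2c(OC)cc(OC)cc2OC | intermediate
8 | acetic anhydride | CC(=O)OC(C)=O | reagent (starting material)
9 | (3S,4R)-4-(3-acetyl-2,4,6-trimethoxyphenyl)-1-methylpiperidin-3-yl acetate | CC(=O)O[C@@H]2CN(C)CC[C@@H]2c2c(OC)c(C(C)=O)c(OC)cc2OC | intermediate
10 | ethyl acetate | CCOC(C)=O | reagent (starting material)
11 | 1-{2,4,6-trimethoxy-3-[(3S,4R)-3-hydroxy-1-methylpiperidin-4-yl]phenyl}butane-1,3-dione | O[C@@H]2CN(C)CC[C@@H]2c2c(OC)c(C(=O)CC(C)=O)c(OC)cc2OC | intermediate
12 | rohitukine | O[C@@H]2CN(C)CC[C@@H]2c2c(O)cc(O)c3c(=O)cc(C)oc23 | intermediate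
13 | 3,4-dimethoxybenzoyl chloride | COc1ccc(C(=O)Cl)cc1OC | reagent (starting material)
14 | chrotacumine D | COc1ccc(C(=O)O[C@@H]2CN(C)CC[C@@H]2c2c(O)cc(O)c3c(=O)cc(C)oc23)cc1OC | target

## Totals
Total steps: 8. Longest linear sequence: 8 (1 → 3 → 5 → 6 → 7 → 9 → 11 → 12 → 14).

## Three steps most likely to fail
1. **Step 4 (DKR-ATH):** Selectivity for the cis (3S,4R) pair on this hindered α-aryl ketone is unproven, and so is the catalyst handedness.
   - Fallback: reduce ketone 6 with L-Selectride at −78 °C (equatorial attack gives the axial, cis OH) to make racemic cis alcohol. Then resolve it with dibenzoyl-tartaric acid, or use a commercial ketoreductase (KRED) panel.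
2. **Step 7 (pyridine·HCl, 180 °C):**
   - The regiochemistry of cyclisation (8- versus 6-piperidinyl chromone) is uncertain.
   - The benzylic C4 stereocenter could epimerise at this temperature.
   - The β-amino alcohol could decompose.
   - Fallback: change the sequence so the piperidine is added to a pre-formed chromone. Condense noreugenin (5,7-dihydroxy-2-methylchromone) with 1-methyl-4-piperidone (AcOH/HCl) to give the 8-(tetrahydropyridinyl)chromone. Then repeat the hydroboration, oxidation and DKR-ATH sequence on that phenolic chromone.
3. **Step 8 (chemoselective 3-O-aroylation):** The 7-OH may also be acylated, giving bis-ester.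
   - Fallback: acylate exhaustively with excess veratroyl chloride, Et3N and DMAP. Then selectively cleave the more labile 7-O-aryl ester with mild nucleophilic base (NH3/MeOH or imidazole in MeOH), which leaves the secondary alkyl ester.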